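**Strategy.** Ring A (eudesmane numbering) is taken apart at its C1–C2 ethano unit, which bridges C3 and the quaternary C10. A Diels–Alder reaction between phenyl vinyl sulfone (an ethylene equivalent) and a semicyclic 2-ethoxydiene, C3=C4(OEt)–C5=C10, built on a menthone-derived ring B, forms C2–C3 and C1–C10 together, closes ring A and sets C10 anti to the pseudoaxial C6 silyloxy group. The diene precursor is a 2-(1-ethoxyvinyl)cyclohexenyl silyl ether carrying the C6 and C7 stereocentres. The C4 enol ether then becomes a ketone (C5 set by protonation), and an enol triflate/methylation sequence installs the C3=C4 methyl alkene before late esterification.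

Key step: step 6

Remark 1: eudesmane numbering is used for all ring carbons: C10 is the methyl-bearing ring-fusion carbon, C5 the other fusion carbon, C6 the oxygenated carbon, C7 the isopropyl carbon, C4 the carbon that finally carries the C15 methyl; β is the face of the C10 methyl (C14).
Remark 2: (−)-menthone free of isomenthone is assumed, because isomenthone would lead to the enantiomeric piperitone and erode enantiomeric purity.
Remark 3: the sulfone-bearing C1 centre of compound 10 is carried as a mixture of epimers and is removed in step 7.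

**Step 1**
Reactants: 1 (−)-menthone
Product: 3 (S)-piperitone, via trimethylsilyl enol ether 2 (not isolated)
Conditions: LiN(i-Pr)2, Me3SiCl, THF, −78 °C; crude 2, then Pd(OAc)2 (10 mol %), O2 (1 atm), DMSO, rt
Reagents that add atoms: none
Why: Kinetic deprotonation at the methylene α-carbon (away from the isopropyl-bearing methine) and O-silylation give the less substituted silyl enol ether, whose Saegusa–Ito oxidation (divalent palladium enolate, β-hydride elimination, reoxidation by O2) should give the enone without touching the isopropyl-bearing stereocentre; the methyl-bearing stereocentre is deliberately destroyed.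

**Step 2**
Reactants: 3 (S)-piperitone
Product: 4 (6S)-2-iodo-3-methyl-6-(propan-2-yl)cyclohex-2-en-1-one
Conditions: I2, pyridine, DMAP (cat.), CH2Cl2, rt, dark
Reagents that add atoms: iodine, II
Why: α-Iodination of a cyclic enone (amine conjugate addition, iodination of the enolate, elimination) forms no stereocentre, and the weakly basic medium should leave the enolisable C7 centre intact.

**Step 3**
Reactants: 4 (6S)-2-iodo-3-methyl-6-(propan-2-yl)cyclohex-2-en-1-one
Product: 5 (1R,6S)-2-iodo-3-methyl-6-(propan-2-yl)cyclohex-2-en-1-ol (hydroxyl cis to isopropyl)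
Conditions: LiBH(s-Bu)3, THF, −78 °C; then aq. NaOH, H2O2, 0 °C
Reagents that add atoms: none
Why: The bulky trialkylborohydride should add 1,2 from the α-face (equatorial trajectory, as in the menthone to neomenthol reduction), placing the new C6 hydroxyl β and cis to the isopropyl group, while β,β-disubstitution of the enone disfavours conjugate reduction.

**Step 4**
Reactants: 5 (1R,6S)-2-iodo-3-methyl-6-(propan-2-yl)cyclohex-2-en-1-ol
Product: 6 tert-butyl{[(1R,6S)-2-iodo-3-methyl-6-(propan-2-yl)cyclohex-2-en-1-yl]oxy}dimethylsilane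
Conditions: TBSOTf, 2,6-lutidine, CH2Cl2, −78 to 0 °C
Reagents that add atoms: tert-butyldimethylsilyl trifluoromethanesulfonate, CC(C)(C)[Si](C)(C)OS(=O)(=O)C(F)(F)F
Why: Silylation of the hindered secondary alcohol with the silyl triflate protects the oxygen and turns it into the bulky pseudoaxial control element needed in step 6.

**Step 5**
Reactants: 6 tert-butyl{[(1R,6S)-2-iodo-3-methyl-6-(propan-2-yl)cyclohex-2-en-1-yl]oxy}dimethylsilane; 7 tributyl(1-ethoxyethenyl)stannane
Product: 8 tert-butyl{[(1R,6S)-2-(1-ethoxyethenyl)-3-methyl-6-(propan-2-yl)cyclohex-2-en-1-yl]oxy}dimethylsilane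
Conditions: Pd(PPh3)4 (5 mol %), CuI (10 mol %), CsF, DMF, 45 °C
Reagents that add atoms: none
Why: Stille coupling of the alkenyl iodide (oxidative addition to zerovalent palladium, copper- and fluoride-assisted transmetalation, reductive elimination) should install the 1-ethoxyvinyl group and complete the electron-rich 2-ethoxydiene without affecting the stereocentres.

**Step 6**
Reactants: 8 tert-butyl{[(1R,6S)-2-(1-ethoxyethenyl)-3-methyl-6-(propan-2-yl)cyclohex-2-en-1-yl]oxy}dimethylsilane; 9 phenyl vinyl sulfone
Product: 10 6β-(tert-butyldimethylsilyloxy)-4-ethoxy-1-(phenylsulfonyl)-15-noreudesm-4-ene (C1 epimers)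
Conditions: toluene, BHT (cat.), 120 °C, sealed tube
Reagents that add atoms: none
Why: A thermal, normal-electron-demand [4+2] cycloaddition in which the electron-rich diene C3=C4(OEt)–C5=C10 adds suprafacially to the sulfonyl-activated alkene through a concerted but strongly asynchronous transition state, the C3–C2 bond from the enol-ether terminus leading and the C1–C10 bond to the fully substituted terminus following. The closest known reaction type is the Diels–Alder reaction of 2-alkoxy- and 2-silyloxy-1,3-dienes, including 1-vinylcyclohexene-type dienes, with phenyl vinyl sulfone used as an ethylene equivalent. Ring A is closed by intermolecular [4+2] annulation onto the C5=C10 bond of ring B, both new sigma bonds forming on the same face of the diene. The C10 centre is controlled by the C6 silyloxy group, which is held pseudoaxial on the β-face by allylic strain against the C5 substituent and by the equatorial C7 isopropyl group, so the dienophile should approach from the α-face and leave the C10 methyl β; the C1 sulfonyl centre is not controlled and is erased in step 7. The step needs facial selectivity, secured by that pseudoaxial silyloxy group, and enough reactivity to engage a diene whose C10 terminus carries a cis methyl group, secured by the donor ethoxy group and the asynchronous bonding; regiochemistry (sulfone expected at C1, para to the ethoxy carbon) is immaterial because the sulfone is removed.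

**Step 7**
Reactants: 10 6β-(tert-butyldimethylsilyloxy)-4-ethoxy-1-(phenylsulfonyl)-15-noreudesm-4-ene
Product: 12 6β-(tert-butyldimethylsilyloxy)-15-nor-5αH-eudesman-4-one, via desulfonylated enol ether 11 (not isolated)
Conditions: Na/Hg (6 % Na), Na2HPO4, MeOH/THF, −20 to 0 °C; then 1 M HCl, THF, 0 °C
Reagents that add atoms: water, O
Why: Reductive desulfonylation by electron transfer (loss of benzenesulfinate, protonation at C1) is followed in the same flask by mild acid hydrolysis of the enol ether, in which C5 should be protonated on the α-face, anti to the axial C10 methyl and the C6 silyloxy group, to give the trans-fused ketone; the mild acid is chosen to avoid β-elimination of the silanol.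

**Step 8**
Reactants: 12 6β-(tert-butyldimethylsilyloxy)-15-nor-5αH-eudesman-4-one
Product: 13 6β-(tert-butyldimethylsilyloxy)-15-nor-5αH-eudesm-3-en-4-yl trifluoromethanesulfonate
Conditions: KN(SiMe3)2, THF, −78 °C; then PhNTf2, −78 to 0 °C
Reagents that add atoms: N-phenylbis(trifluoromethanesulfonimide), O=S(=O)(N(c1ccccc1)S(=O)(=O)C(F)(F)F)C(F)(F)F
Why: Kinetic enolisation should occur at the accessible C3 methylene and not at the hindered C5 methine, and O-triflation of that enolate fixes the double bond at C3=C4.

**Step 9**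
Reactants: 13 6β-(tert-butyldimethylsilyloxy)-15-nor-5αH-eudesm-3-en-4-yl trifluoromethanesulfonate
Product: 14 6β-(tert-butyldimethylsilyloxy)-5αH-eudesm-3-ene
Conditions: MeMgBr, Fe(acac)3 (5 mol %), THF/NMP, −30 to 0 °C
Reagents that add atoms: methylmagnesium bromide, C[Mg]Br
Why: Iron-catalysed cross-coupling of the alkenyl triflate with the methyl Grignard reagent (Kumada-type) should replace the triflate by the C15 methyl group with the double bond held at C3=C4.

**Step 10**
Reactants: 14 6β-(tert-butyldimethylsilyloxy)-5αH-eudesm-3-ene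
Product: 15 5αH-eudesm-3-en-6β-ol, (1R,2S,4aR,8aR)-4a,8-dimethyl-2-(propan-2-yl)-1,2,3,4,4a,5,6,8a-octahydronaphthalen-1-ol
Conditions: Bu4NF, THF, 50 °C
Reagents that add atoms: none
Why: Fluoride-induced cleavage of the silyl ether liberates the axial 6β-alcohol without any change at carbon.

**Step 11**
Reactants: 15 5αH-eudesm-3-en-6β-ol; 16 Meldrum's acid (2,2-dimethyl-1,3-dioxane-4,6-dione)
Product: 17 hydrogen malonate of 15, 3-oxo-3-{[(1R,2S,4aR,8aR)-4a,8-dimethyl-2-(propan-2-yl)-1,2,3,4,4a,5,6,8a-octahydronaphthalen-1-yl]oxy}propanoic acid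
Conditions: toluene, 100 °C
Reagents that add atoms: none
Why: Alcoholysis of Meldrum's acid (acyl transfer with loss of acetone) is a thermal acylation suited to hindered alcohols and should give the hydrogen malonate with retention at C6, since only the O–H bond is engaged.

**Step 12**
Reactants: 17 hydrogen malonate of 15; 18 4-hydroxybenzaldehyde
Product: 19 target, (1R,2S,4aR,8aR)-4a,8-dimethyl-2-(propan-2-yl)-1,2,3,4,4a,5,6,8a-octahydronaphthalen-1-yl (2E)-3-(4-hydroxyphenyl)prop-2-enoate
Conditions: pyridine, piperidine (cat.), 70 °C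
Reagents that add atoms: none
Why: Knoevenagel–Doebner condensation of the hydrogen malonate with the aldehyde, with decarboxylative elimination, should give the (E)-cinnamate directly and tolerates the free phenol.

**Compound list**

1 | (−)-menthone, (2S,5R)-5-methyl-2-(propan-2-yl)cyclohexan-1-one | CC(C)[C@@H]1CC[C@@H](C)CC1=O | starting material
2 | trimethyl{[(3R,6S)-3-methyl-6-(propan-2-yl)cyclohex-1-en-1-yl]oxy}silane | CC(C)[C@@H]1CC[C@@H](C)C=C1O[Si](C)(C)C | intermediate (not isolated)
3 | (S)-piperitone, (6S)-3-methyl-6-(propan-2-yl)cyclohex-2-en-1-one | CC(C)[C@@H]1CCC(C)=CC1=O | intermediate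
4 | (6S)-2-iodo-3-methyl-6-(propan-2-yl)cyclohex-2-en-1-one | CC(C)[C@@H]1CCC(C)=C(I)C1=O | intermediate
5 | (1R,6S)-2-iodo-3-methyl-6-(propan-2-yl)cyclohex-2-en-1-ol | CC(C)[C@@H]1CCC(C)=C(I)[C@@H]1O | intermediate
6 | tert-butyl{[(1R,6S)-2-iodo-3-methyl-6-(propan-2-yl)cyclohex-2-en-1-yl]oxy}dimethylsilane | CC(C)[C@@H]1CCC(C)=C(I)[C@@H]1O[Si](C)(C)C(C)(C)C | intermediate
7 | tributyl(1-ethoxyethenyl)stannane | CCCC[Sn](CCCC)(CCCC)C(=C)OCC | starting material
8 | tert-butyl{[(1R,6S)-2-(1-ethoxyethenyl)-3-methyl-6-(propan-2-yl)cyclohex-2-en-1-yl]oxy}dimethylsilane | CC(C)[C@@H]1CCC(C)=C(C(=C)OCC)[C@@H]1O[Si](C)(C)C(C)(C)C | intermediate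
9 | phenyl vinyl sulfone | C=CS(=O)(=O)c1ccccc1 | starting material
10 | 6β-(tert-butyldimethylsilyloxy)-4-ethoxy-1-(phenylsulfonyl)-15-noreudesm-4-ene (10β-methyl, 7β-isopropyl, C1 epimers) | CCOC1=C2[C@H](O[Si](C)(C)C(C)(C)C)[C@H](C(C)C)CC[C@@]2(C)C(S(=O)(=O)c3ccccc3)CC1 | intermediate
11 | 6β-(tert-butyldimethylsilyloxy)-4-ethoxy-15-noreudesm-4-ene | CCOC1=C2[C@H](O[Si](C)(C)C(C)(C)C)[C@H](C(C)C)CC[C@@]2(C)CCC1 | intermediate (not isolated)
12 | 6β-(tert-butyldimethylsilyloxy)-15-nor-5αH-eudesman-4-one (trans-fused) | O=C1CCC[C@]2(C)CC[C@@H](C(C)C)[C@@H](O[Si](C)(C)C(C)(C)C)[C@@H]12 | intermediate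
13 | 6β-(tert-butyldimethylsilyloxy)-15-nor-5αH-eudesm-3-en-4-yl trifluoromethanesulfonate | FC(F)(F)S(=O)(=O)OC1=CCC[C@]2(C)CC[C@@H](C(C)C)[C@@H](O[Si](C)(C)C(C)(C)C)[C@@H]12 | intermediate
14 | 6β-(tert-butyldimethylsilyloxy)-5αH-eudesm-3-ene | CC1=CCC[C@]2(C)CC[C@@H](C(C)C)[C@@H](O[Si](C)(C)C(C)(C)C)[C@@H]12 | intermediate
15 | 5αH-eudesm-3-en-6β-ol | CC1=CCC[C@]2(C)CC[C@@H](C(C)C)[C@@H](O)[C@@H]12 | intermediate
16 | Meldrum's acid | CC1(C)OC(=O)CC(=O)O1 | starting material
17 | hydrogen malonate of 5αH-eudesm-3-en-6β-ol | CC1=CCC[C@]2(C)CC[C@@H](C(C)C)[C@@H](OC(=O)CC(=O)O)[C@@H]12 | intermediate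
18 | 4-hydroxybenzaldehyde | O=Cc1ccc(O)cc1 | starting material
19 | 6β-[(E)-4-hydroxycinnamoyloxy]-5αH-eudesm-3-ene | CC1=CCC[C@]2(C)CC[C@@H](C(C)C)[C@@H](OC(=O)/C=C/c3ccc(O)cc3)[C@@H]12 | target

**Totals.** Total step count: 12. Longest linear sequence: 12 steps (1 to 19).

**Steps most likely to fail**

Step 6. The cycloaddition may stall because the cis methyl group at the C10 terminus keeps the diene out of the s-cis conformation, or a [1,5]-hydrogen shift of the diene may overtake it on heating. The fallback builds the same two bonds by an anionic double Michael annulation. It sets out from diene 8, which is hydrolysed (PPTS, wet acetone) to the methyl ketone 1-[(5S,6R)-6-(tert-butyldimethylsilyloxy)-2-methyl-5-(propan-2-yl)cyclohex-1-en-1-yl]ethanone F1. Its cross-conjugated lithium dienolate (LiN(i-Pr)2, THF, −78 °C) should add through C3 to phenyl vinyl sulfone 9, and the resulting α-sulfonyl carbanion should close onto C10 of the enone from the α-face to give 6β-(tert-butyldimethylsilyloxy)-1-(phenylsulfonyl)-15-nor-5αH-eudesman-4-one F2. Buffered sodium amalgam (Na/Hg, Na2HPO4, MeOH, −20 °C) then removes the sulfone, and the route is rejoined at ketone 12.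

Step 3. Hydride delivery may occur along the axial trajectory and give mainly the trans alcohol, which would also weaken the facial control of step 6. The fallback corrects the centre by inversion. It sets out from iodoenone 4: Luche reduction (NaBH4, CeCl3·7H2O, MeOH, −78 °C) should give the trans alcohol (1S,6S)-2-iodo-3-methyl-6-(propan-2-yl)cyclohex-2-en-1-ol F3. Mitsunobu inversion with 4-nitrobenzoic acid (PPh3, DIAD, THF) gives (1R,6S)-2-iodo-3-methyl-6-(propan-2-yl)cyclohex-2-en-1-yl 4-nitrobenzoate F4, and methanolysis (K2CO3, MeOH) returns to alcohol 5.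

Step 11. Acyl transfer to the axial C6 hydroxyl, which is flanked by the isopropyl group and the C10 methyl, may be too slow, so that Meldrum's acid decomposes first or the half-ester decarboxylates to the acetate. The fallback attaches the complete cinnamoyl unit in one acylation. It sets out from alcohol 15, which is acylated (Et3N, DMAP, CH2Cl2, 40 °C) with (E)-4-acetoxycinnamoyl chloride F5, made in the flask from commercial (E)-4-acetoxycinnamic acid (oxalyl chloride, DMF cat.). This gives 6β-[(E)-4-acetoxycinnamoyloxy]-5αH-eudesm-3-ene F6. Selective methanolysis of the aryl acetate (K2CO3, MeOH, 0 °C) comes back to the route at target 19, bypassing 17.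

**Further compounds**

F1 | step 6 | 1-[(5S,6R)-6-(tert-butyldimethylsilyloxy)-2-methyl-5-(propan-2-yl)cyclohex-1-en-1-yl]ethanone | CC(C)[C@@H]1CCC(C)=C(C(C)=O)[C@@H]1O[Si](C)(C)C(C)(C)C
F2 | step 6 | 6β-(tert-butyldimethylsilyloxy)-1-(phenylsulfonyl)-15-nor-5αH-eudesman-4-one (C1 epimers) | O=C1CCC(S(=O)(=O)c3ccccc3)[C@]2(C)CC[C@@H](C(C)C)[C@@H](O[Si](C)(C)C(C)(C)C)[C@@H]12
F3 | step 3 | (1S,6S)-2-iodo-3-methyl-6-(propan-2-yl)cyclohex-2-en-1-ol | CC(C)[C@@H]1CCC(C)=C(I)[C@H]1O
F4 | step 3 | (1R,6S)-2-iodo-3-methyl-6-(propan-2-yl)cyclohex-2-en-1-yl 4-nitrobenzoate | CC(C)[C@@H]1CCC(C)=C(I)[C@@H]1OC(=O)c1ccc(cc1)[N+](=O)[O-]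
F5 | step 11 | (E)-4-acetoxycinnamoyl chloride | CC(=O)Oc1ccc(/C=C/C(Cl)=O)cc1
F6 | step 11 | 6β-[(E)-4-acetoxycinnamoyloxy]-5αH-eudesm-3-ene | CC1=CCC[C@]2(C)CC[C@@H](C(C)C)[C@@H](OC(=O)/C=C/c3ccc(OC(C)=O)cc3)[C@@H]12
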